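## Structural features

Benzofuran numbering is used throughout (O1, C2, C3, C3a, C4–C7, C7a); the hydroxymethyl carbon on C3 is called C9.

- The target 27 is a phenylcoumaran neolignan: benzene ring A (C3a–C7a) is fused to a dihydrofuran ring (O1, C2, C3). C2 carries a 4-hydroxy-3,5-dimethoxyphenyl ring (ring C), C3 a hydroxymethyl group, C7 a methoxy group and C5 an (E)-3-hydroxyprop-1-enyl chain.
- C2 (R) and C3 (S) are the only stereocentres; they are adjacent and trans.
- C2 is both a benzylic ether of ring C and the alkyl carbon of an aryl ether of ring A. Once the para-phenol of ring C is free, acid or strong base can break O1–C2 through a quinone methide.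
- The cinnamyl alcohol is acid-sensitive and the electron-rich phenol is easily oxidised.
- The real difficulty is to fix C2 and C3 absolutely and trans, and then never to expose C2 to ionising conditions. A second issue is the 1,2,3,5-substitution pattern of ring A.
- The key step uses the fact that C7a, C3a, O1, C2 and C3 can be read as the carbonyl carbon, α-carbon, ring oxygen, γ-carbon and β-carbon of a trans-disubstituted γ-butyrolactone.
- The remaining ring A carbons C4–C7, with the side-chain precursor on C5 (para to O1) and the methoxy group on C7, map onto the diene of a 3-methoxy-2-pyrone-5-carboxylate. Both stereocentres can therefore be set on a saturated lactone and ring A annulated last.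

## Logic of the disconnections

**27 to 26.** The two O–Si bonds (phenol of ring C, oxygen on C9) are cut. Both hydroxyls are masked alike so that one buffered fluoride treatment ends the synthesis and no acid meets the cinnamyl alcohol or the C2 ether. The demand is that the phenoxide is never left unbuffered, since it could expel O1 from C2.

**26 to 21 (through 25, 24, 22 and 23).** The side chain is taken back in oxidation level (26 from 25 by hydride), then cut at its C=C bond into 22 (through 24) and the two-carbon ylide 23; 22 comes from 21 by reduction. The whole chain is thereby reduced to a single ester on C5, which is the substituent the benzannulation delivers. The demand is an E-selective olefination under neutral conditions.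

**21 to 12 and 18.** The bonds C3a–C4 and C7–C7a are cut, which removes ring A. What remains is a monocyclic ketene O,S-acetal 12 that holds both stereocentres and a flat pyrone 18 that holds C4–C7 with their substituents. The cut is made here because the C3a=C7a unit is at the oxidation level of a lactone enol derivative, and because C5 (ester) is para to O1, the pattern that coumalate-type dienes give with ketene acetals. The demands are:
- the nucleophilic acetal carbon must pair with C6 of the pyrone;
- aromatisation must expel sulfur and not the ring oxygen;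
- no acid may be present.

**18 to 13 (through 17, 16 and 15).** The O–CH3 bond, then the C3–O bond (formed through the C3–B bond of 16), then the C3–Br bond are cut. Oxygen is brought in through boron because C3 of a 2-pyrone is not an acceptor position, and because alkoxide or hydroxide bases contract 3-bromo-2-pyrones to furan-2-carboxylates. The demand is that only weak bases touch the pyrone.

**12 to 10 (through 11).** The S–CH3 bond is cut and C=S is returned to C=O, which leads to an ordinary protected lactone. The demands are S-alkylation (not C-alkylation) of the enethiolate and a thionation that does not ionise the benzylic C–O bond.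

**10 to 7 (through 9 and 8).** The O–Si bond on C9 is cut, the C9 oxygen level is raised to the carboxylic acid, and the exocyclic N–C(=O) bond to the auxiliary is restored. The demands are reduction of the acid in the presence of the lactone and prompt silylation of 9, whose free primary hydroxyl could translactonise.

**7 to 5 and 2 (through 6).** The C2–C3 bond and the lactone O–C(=O) bond are cut. C2–C3 is the only C–C bond between the two stereocentres, so one aldol reaction sets both. A syn aldol adduct necessarily lactonises to the trans lactone. The fragments are an achiral aldehyde and an imide that carries all four carbons C3, C9, C3a and C7a. The demand is facial control, which the (R)-configured auxiliary of 5 supplies in the sense needed for 2R,3S.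

**5 to 3 and 4; 2 to 1.** An N-acyl bond and an O–Si bond are cut, leading to commercial materials.

## Other disconnections considered

**Alternative 1: asymmetric Prins dioxane on a stilbene.**
- Cut and key step: C3–C9 and C2–O are cut, leading to the E-stilbene A1 (ring A as its acetate with the enoate in place, ring C as its benzyl ether). A confined chiral Brønsted acid would add a CH2O oligomer across C2=C3. C3, next to the acetoxy-deactivated ring A, takes the new carbon; the cation develops at C2 next to the electron-rich ring C; closure gives the trans-4,5-diaryl-1,3-dioxane A2.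
- In favour: both stereocentres and C9 come from one catalytic step on a flat, easily assembled substrate, without an auxiliary. The regiochemistry is supported by the electronic difference between the rings. On catalyst economy and probably on step count it is the better plan.
- Against:
  - Syn addition to the E-alkene gives A2 with C2 in the configuration opposite to that of 27. The dihydrofuran must then be closed by the ring A phenol with inversion at a para-alkoxybenzylic carbon, the centre that ionises most easily. A cationic closure could still give the trans product under control of C3, so this is a risk, not a flaw of principle.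
  - A formaldehyde acetal is very robust, and opening it needs acid harsher than anything in the chosen route.
  - Confined-acid Prins reactions are best established for terminal aryl olefins; an oxygen-rich internal stilbene is an extrapolation.
  - The benzyl ether must be removed beside an alkene.
- Comparison: both plans set C2 and C3 in one step (equal). The chosen plan does so by an auxiliary aldol of predictable sense and never substitutes at C2 afterwards, whereas A2 must be substituted at C2. The alternative works through benzylic cations, which the chosen plan avoids.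

**Alternative 2: oxidative para-quinone methide cyclisation.**
- Cut and key step: O1–C2 is cut. In the precursor A3, C3 is already configured and C2 is a methylene group. Ag2O would oxidise the 4-alkyl-2,6-dimethoxyphenol of ring C to its para-quinone methide, and the ortho-hydroxyl of ring A would add to the exocyclic carbon in a 5-exo closure to give A4.
- In favour: no protecting groups; the sensitive benzylic ether is formed last and under neutral conditions; the syringyl phenol is the more easily oxidised of the two; the bromide of A4 accepts the whole side chain in one coupling. On protecting-group and step economy after C3 is in place it is better than the chosen plan.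
- Against:
  - A3 needs its own asymmetric synthesis of a benzylic centre, most likely by an auxiliary alkylation, so there is no saving over the aldol (equal on this point).
  - C2 is set by substrate control only, so a cis/trans mixture is possible.
  - The quinone methide can tautomerise to the stilbene by loss of H-3, which erases the only pre-set centre, or be trapped intermolecularly.
  - A4 is a free para-hydroxybenzyl ether from the moment it forms, so the coupling must tolerate the most labile form of C2.
- Comparison: the chosen plan fixes both centres together, with defined relative and absolute configuration, before ring A exists, and keeps C2 protected to the last step. The alternative is shorter but relies on a diastereoselection that no reagent can tune.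

**Alternative 3: dearomative arylcarbonylation of a benzofuran.**
- Cut and key step: C2–aryl and C3–C9 are cut, leading to the benzofuran A5, the aryl iodide A6, CO and MeOH. The cationic aryl–palladium species from A6, Pd(OAc)2, a chiral bisphosphine and AgOTf would add across C2=C3 with the aryl group at C2. The benzylic C3–Pd bond has no syn β-hydrogen, so it would insert CO and be cleaved by MeOH to give the cis ester A7.
- In favour: three simple components, a catalytic enantioselective step, two bonds at once, and the shortest sequence of all the plans (better on step economy and convergence).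
- Against:
  - Syn carbopalladation gives the cis isomer, so C3 must be epimerised. Under base the ester enolate can expel the ring A phenoxide and re-close, which would racemise C2, the only centre that then carries the absolute information.
  - Intermolecular enantioselective versions of this reaction on benzofurans are less established than intramolecular ones.
  - The aryl chloride must stay inert and later be coupled at an electron-rich position.
- Comparison: both plans make C9 at the carboxyl level and reduce it later (equal). The chosen plan obtains the trans arrangement directly and irreversibly and has no step in which C2–O can break. The alternative is shorter and catalytic but carries the epimerisation problem.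

Key step: step 12

## Remarks before the steps

- Methyl 4-chloro-4-oxobutanoate (4) and the ylide 23 are taken as commercial. Compound 4 replaces a succinic anhydride opening and activation.
- The phenol is protected as a triisopropylsilyl ether instead of an acetal so that both protecting groups fall to fluoride in the last step and no acid is needed.
- The syn-aldol adduct 6 is assumed to lactonise in the flask after oxidative work-up, with catalytic acid if needed.
- Direct methoxide displacement on the bromopyrone 15 is not used, for the reason given under the disconnections.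

## Route

Step 1
Reactants: 1 syringaldehyde
Product: 2 3,5-dimethoxy-4-(triisopropylsilyloxy)benzaldehyde
Conditions: TIPSCl, imidazole, DMF, 25 °C
Reagents that add atoms: chlorotriisopropylsilane (TIPSCl), CC(C)[Si](Cl)(C(C)C)C(C)C
Why: Imidazole-mediated silylation of the phenol. The hindered aryl silyl ether, flanked by two methoxy groups, should tolerate the boron aldol, peroxide hydrolysis, hydride and amide-base steps and is removed by fluoride at the end.

Step 2
Reactants: 3 (R)-4-benzyl-1,3-oxazolidin-2-one; 4 methyl 4-chloro-4-oxobutanoate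
Product: 5 methyl 4-[(4R)-4-benzyl-2-oxo-1,3-oxazolidin-3-yl]-4-oxobutanoate
Conditions: n-BuLi, THF, −78 °C; then 4, −78 to 0 °C
Reagents that add atoms: none
Why: N-acylation of the lithiated oxazolidinone by the acid chloride; the methyl ester is far less electrophilic and stays intact at low temperature.

Step 3
Reactants: 5 methyl 4-[(4R)-4-benzyl-2-oxo-1,3-oxazolidin-3-yl]-4-oxobutanoate; 2 3,5-dimethoxy-4-(triisopropylsilyloxy)benzaldehyde
Product: 7 (4R)-4-benzyl-3-{[(2R,3R)-2-[3,5-dimethoxy-4-(triisopropylsilyloxy)phenyl]-5-oxooxolan-3-yl]carbonyl}-1,3-oxazolidin-2-one, via syn-aldol hydroxy ester 6 (not isolated)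
Conditions: Bu2BOTf, Et3N, CH2Cl2, 0 °C; 2, −78 to 0 °C; H2O2, pH 7 buffer, MeOH, 0 °C; PPTS (cat.), CH2Cl2, 25 °C
Reagents that add atoms: none
Why: Evans boron syn-aldol reaction: the imide α-CH2 is enolised in preference to the ester α-CH2 to give the Z-boron enolate, and the chair transition state, with the benzyl group of the (R)-auxiliary blocking one face, sets the carbinol carbon (future C2) as R and the α-carbon (future C3) in the syn sense. The aldol oxygen then closes on the γ-ester, and a syn adduct can only give the trans-2,3-disubstituted lactone.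

Step 4
Reactants: 7 lactone imide
Product: 8 (2R,3R)-2-[3,5-dimethoxy-4-(triisopropylsilyloxy)phenyl]-5-oxooxolane-3-carboxylic acid
Conditions: LiOH, H2O2, THF/H2O, 0 °C; Na2SO3; 1 M HCl to pH 3
Reagents that add atoms: hydrogen peroxide (acting as LiOOH), OO
Why: Evans hydrolysis: hydroperoxide attacks the exocyclic imide carbonyl selectively and sulfite reduces the peracid. Any lactone opened by hydroxide recloses on acidification, because only the five-membered lactone can form.

Step 5
Reactants: 8 lactone acid
Product: 9 (4S,5R)-5-[3,5-dimethoxy-4-(triisopropylsilyloxy)phenyl]-4-(hydroxymethyl)oxolan-2-one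
Conditions: BH3·SMe2, THF, 0 to 25 °C; MeOH
Reagents that add atoms: none
Why: Borane reduces a free carboxylic acid (through its acyloxyborane) much faster than a lactone. The descriptor at the former α-carbon changes to S only because the priorities change.

Step 6
Reactants: 9 hydroxymethyl lactone
Product: 10 (4S,5R)-5-[3,5-dimethoxy-4-(triisopropylsilyloxy)phenyl]-4-[(triisopropylsilyloxy)methyl]oxolan-2-one
Conditions: TIPSCl, imidazole, DMF, 0 to 25 °C
Reagents that add atoms: chlorotriisopropylsilane (TIPSCl), CC(C)[Si](Cl)(C(C)C)C(C)C
Why: Standard silylation of a primary alcohol, carried out at once so that the hydroxyl cannot translactonise onto the lactone carbonyl.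

Step 7
Reactants: 10 silylated lactone
Product: 11 (4S,5R)-5-[3,5-dimethoxy-4-(triisopropylsilyloxy)phenyl]-4-[(triisopropylsilyloxy)methyl]oxolane-2-thione
Conditions: Lawesson's reagent, PhMe, 100 °C
Reagents that add atoms: Lawesson's reagent, COc1ccc(cc1)P1(=S)SP(=S)(S1)c1ccc(OC)cc1
Why: Oxygen-to-sulfur exchange at the lactone carbonyl through a four-membered P–S–C–O intermediate (Wittig-like), a known conversion of γ-lactones into thionolactones. The silyl ethers and the stereocentres are not involved.

Step 8
Reactants: 11 thionolactone
Product: 12 (2R,3S)-2-[3,5-dimethoxy-4-(triisopropylsilyloxy)phenyl]-5-(methylsulfanyl)-3-[(triisopropylsilyloxy)methyl]-2,3-dihydrofuran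
Conditions: LiN(iPr)2, THF, −78 °C; MeI, −78 to −20 °C; Et3N-buffered work-up
Reagents that add atoms: iodomethane, CI
Why: The α-CH2 of the thionolactone is deprotonated to the lithium enethiolate, whose soft sulfur is alkylated by MeI to give the ketene O,S-acetal. The carbanion has no β-leaving group, so both stereocentres stay as set; the acid-labile product is used without storage.

Step 9
Reactants: 13 methyl coumalate
Product: 15 methyl 3-bromo-2-oxo-2H-pyran-5-carboxylate, via dibromide adduct 14 (not isolated)
Conditions: Br2, CH2Cl2, 0 to 25 °C; then Et3N, 0 °C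
Reagents that add atoms: bromine, BrBr
Why: Electrophilic bromination of the 2-pyrone by addition–elimination. C3 is the free nucleophilic position (C5 carries the ester), and Et3N removes HBr from the adduct.

Step 10
Reactants: 15 methyl 3-bromo-2-oxo-2H-pyran-5-carboxylate
Product: 17 methyl 3-hydroxy-2-oxo-2H-pyran-5-carboxylate, via pinacol boronate 16 (not isolated)
Conditions: B2pin2, PdCl2(dppf) (cat.), KOAc, 1,4-dioxane, 80 °C; then 30% H2O2, pH 7 phosphate buffer, THF, 0 °C
Reagents that add atoms: hydrogen peroxide, OO; bis(pinacolato)diboron, CC1(C)OB(OC1(C)C)B1OC(C)(C)C(C)(C)O1 (its atoms stay only in 16)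
Why: Miyaura borylation: zerovalent palladium inserts into the C3–Br bond and acetate, a base too weak to contract the ring, mediates transfer of boron. Buffered peroxide then converts C–B into C–O by 1,2-migration and gives the stable enol.

Step 11
Reactants: 17 methyl 3-hydroxy-2-oxo-2H-pyran-5-carboxylate
Product: 18 methyl 3-methoxy-2-oxo-2H-pyran-5-carboxylate
Conditions: MeI, K2CO3, acetone, 25 °C
Reagents that add atoms: iodomethane, CI
Why: Williamson O-methylation of the acidic enolic hydroxyl under mild carbonate conditions in an aprotic solvent.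

Step 12
Reactants: 12 ketene O,S-acetal; 18 methyl 3-methoxy-2-oxo-2H-pyran-5-carboxylate
Product: 21 methyl (2R,3S)-2-[3,5-dimethoxy-4-(triisopropylsilyloxy)phenyl]-7-methoxy-3-[(triisopropylsilyloxy)methyl]-2,3-dihydro-1-benzofuran-5-carboxylate, via bridged lactone cycloadduct 19 (not isolated), via cyclohexadiene 20 (not isolated)
Conditions: PhMe, 100 °C, Ar sweep; then DBU, 25 °C
Reagents that add atoms: none
Why: The C=C bond of 12, raised in energy by oxygen and sulfur, and the electron-poor diene C3=C4–C5=C6 of 18 combine in an inverse-electron-demand [4+2] cycloaddition that is probably asynchronous: the nucleophilic acetal β-carbon (future C3a) bonds first to C6 of the pyrone, the acceptor position of both the ring carbonyl and the ester, and the acetal carbon (future C7a) then bonds to the methoxy-bearing C3. This orientation places the methoxy group on C7 and the ester on C5, para to O1, as is known for coumalate esters with ketene acetals and enol ethers, the closest known reaction type. Ring A is closed by this intermolecular [4+2] annulation across the lactone-derived C3a–C7a bond, and the bridged lactone 19 then loses CO2 by retro-[4+2] reaction to give diene 20. For aromatisation DBU removes H-3a, which is γ to the ester, and the dienolate expels methanethiolate (E1cB), a softer and much less basic leaving group than the ring alkoxide, so O1 stays on C7a. No lasting stereocentre is formed: the centres created at C3a and C7a vanish on aromatisation, while C2 and C3 are spectators, C3 being only allylic and C2 bearing an aryl group whose silylated 4-oxygen gives little support to ionisation. The selectivities needed are regiochemistry, secured by the polarisation of both partners, and the choice of leaving group, secured by sulfur and the basic finish; the argon sweep removes MeSH before it can add to unreacted 18.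

Step 13
Reactants: 21 benzofuran ester
Product: 22 {(2R,3S)-2-[3,5-dimethoxy-4-(triisopropylsilyloxy)phenyl]-7-methoxy-3-[(triisopropylsilyloxy)methyl]-2,3-dihydro-1-benzofuran-5-yl}methanol
Conditions: iBu2AlH, CH2Cl2, −78 to 0 °C; aq. potassium sodium tartrate
Reagents that add atoms: none
Why: Hydride reduction of the aryl ester to the benzylic alcohol; silyl ethers and aryl ethers are inert to the reagent.

Step 14
Reactants: 22 benzylic alcohol; 23 methyl (triphenylphosphoranylidene)acetate
Product: 25 methyl (2E)-3-{(2R,3S)-2-[3,5-dimethoxy-4-(triisopropylsilyloxy)phenyl]-7-methoxy-3-[(triisopropylsilyloxy)methyl]-2,3-dihydro-1-benzofuran-5-yl}prop-2-enoate, via aldehyde 24 (not isolated)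
Conditions: MnO2, CH2Cl2, 25 to 40 °C
Reagents that add atoms: none
Why: Tandem oxidation–Wittig reaction: MnO2 oxidises the benzylic alcohol and the aldehyde is trapped at once by the stabilised ylide, which gives the E-enoate. The medium is neutral, so C2 is not at risk.

Step 15
Reactants: 25 enoate
Product: 26 (2E)-3-{(2R,3S)-2-[3,5-dimethoxy-4-(triisopropylsilyloxy)phenyl]-7-methoxy-3-[(triisopropylsilyloxy)methyl]-2,3-dihydro-1-benzofuran-5-yl}prop-2-en-1-ol
Conditions: iBu2AlH, CH2Cl2, −78 °C; aq. potassium sodium tartrate
Reagents that add atoms: none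
Why: 1,2-Reduction of the α,β-unsaturated ester at low temperature gives the allylic alcohol with the E double bond unchanged.

Step 16
Reactants: 26 bis-silyl ether
Product: 27 4-[(2R,3S)-3-(hydroxymethyl)-5-[(1E)-3-hydroxyprop-1-en-1-yl]-7-methoxy-2,3-dihydro-1-benzofuran-2-yl]-2,6-dimethoxyphenol
Conditions: Bu4NF, AcOH, THF, 0 to 25 °C
Reagents that add atoms: none
Why: Fluoride cleaves both Si–O bonds, the aryl one quickly and the primary alkyl one more slowly. Acetic acid keeps the phenol protonated so that the 4-hydroxybenzyl ether at C2 is not pushed towards a quinone methide, and no acid strong enough to ionise the cinnamyl alcohol is present.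

## Compound list

1 | syringaldehyde (4-hydroxy-3,5-dimethoxybenzaldehyde) | COc1cc(C=O)cc(OC)c1O | starting material
2 | 3,5-dimethoxy-4-(triisopropylsilyloxy)benzaldehyde | COc1cc(C=O)cc(OC)c1O[Si](C(C)C)(C(C)C)C(C)C | intermediate
3 | (R)-4-benzyl-1,3-oxazolidin-2-one | O=C1N[C@H](Cc2ccccc2)CO1 | starting material
4 | methyl 4-chloro-4-oxobutanoate | COC(=O)CCC(Cl)=O | starting material
5 | methyl 4-[(4R)-4-benzyl-2-oxo-1,3-oxazolidin-3-yl]-4-oxobutanoate | COC(=O)CCC(=O)N1[C@H](Cc2ccccc2)COC1=O | intermediate
6 | methyl (3R,4R)-3-{[(4R)-4-benzyl-2-oxo-1,3-oxazolidin-3-yl]carbonyl}-4-[3,5-dimethoxy-4-(triisopropylsilyloxy)phenyl]-4-hydroxybutanoate (syn-aldol adduct) | COC(=O)C[C@@H](C(=O)N1[C@H](Cc2ccccc2)COC1=O)[C@@H](O)c1cc(OC)c(O[Si](C(C)C)(C(C)C)C(C)C)c(OC)c1 | intermediate (not isolated)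
7 | (4R)-4-benzyl-3-{[(2R,3R)-2-[3,5-dimethoxy-4-(triisopropylsilyloxy)phenyl]-5-oxooxolan-3-yl]carbonyl}-1,3-oxazolidin-2-one (trans lactone) | O=C1C[C@@H](C(=O)N2[C@H](Cc3ccccc3)COC2=O)[C@H](c2cc(OC)c(O[Si](C(C)C)(C(C)C)C(C)C)c(OC)c2)O1 | intermediate
8 | (2R,3R)-2-[3,5-dimethoxy-4-(triisopropylsilyloxy)phenyl]-5-oxooxolane-3-carboxylic acid | O=C1C[C@@H](C(=O)O)[C@H](c2cc(OC)c(O[Si](C(C)C)(C(C)C)C(C)C)c(OC)c2)O1 | intermediate
9 | (4S,5R)-5-[3,5-dimethoxy-4-(triisopropylsilyloxy)phenyl]-4-(hydroxymethyl)oxolan-2-one | O=C1C[C@@H](CO)[C@H](c2cc(OC)c(O[Si](C(C)C)(C(C)C)C(C)C)c(OC)c2)O1 | intermediate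
10 | (4S,5R)-5-[3,5-dimethoxy-4-(triisopropylsilyloxy)phenyl]-4-[(triisopropylsilyloxy)methyl]oxolan-2-one | O=C1C[C@@H](CO[Si](C(C)C)(C(C)C)C(C)C)[C@H](c2cc(OC)c(O[Si](C(C)C)(C(C)C)C(C)C)c(OC)c2)O1 | intermediate
11 | (4S,5R)-5-[3,5-dimethoxy-4-(triisopropylsilyloxy)phenyl]-4-[(triisopropylsilyloxy)methyl]oxolane-2-thione | S=C1C[C@@H](CO[Si](C(C)C)(C(C)C)C(C)C)[C@H](c2cc(OC)c(O[Si](C(C)C)(C(C)C)C(C)C)c(OC)c2)O1 | intermediate
12 | (2R,3S)-2-[3,5-dimethoxy-4-(triisopropylsilyloxy)phenyl]-5-(methylsulfanyl)-3-[(triisopropylsilyloxy)methyl]-2,3-dihydrofuran | COc1cc([C@@H]2OC(SC)=C[C@H]2CO[Si](C(C)C)(C(C)C)C(C)C)cc(OC)c1O[Si](C(C)C)(C(C)C)C(C)C | intermediate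
13 | methyl coumalate (methyl 2-oxo-2H-pyran-5-carboxylate) | COC(=O)C1=COC(=O)C=C1 | starting material
14 | methyl 3,4-dibromo-2-oxo-3,4-dihydro-2H-pyran-5-carboxylate (racemic bromine adduct) | COC(=O)C1=COC(=O)C(Br)C1Br | intermediate (not isolated)
15 | methyl 3-bromo-2-oxo-2H-pyran-5-carboxylate | COC(=O)C1=COC(=O)C(Br)=C1 | intermediate
16 | methyl 2-oxo-3-(4,4,5,5-tetramethyl-1,3,2-dioxaborolan-2-yl)-2H-pyran-5-carboxylate | COC(=O)C1=COC(=O)C(B2OC(C)(C)C(C)(C)O2)=C1 | intermediate (not isolated)
17 | methyl 3-hydroxy-2-oxo-2H-pyran-5-carboxylate | COC(=O)C1=COC(=O)C(O)=C1 | intermediate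
18 | methyl 3-methoxy-2-oxo-2H-pyran-5-carboxylate (same as methyl 5-methoxy-6-oxo-6H-pyran-3-carboxylate) | COC(=O)C1=COC(=O)C(OC)=C1 | intermediate
19 | bridged lactone cycloadduct: 2-oxabicyclo[2.2.2]octenone from 18 (bridgeheads are pyrone C3 with OMe and pyrone C6; CO2Me on the alkene) fused across the new two-carbon bridge to the tetrahydrofuran ring of 12 (SMe on the acetal carbon); configuration of the four new sp3 centres not defined | COC(=O)C1=CC2(OC)C(=O)OC1C3[C@@H](CO[Si](C(C)C)(C(C)C)C(C)C)[C@H](c4cc(OC)c(O[Si](C(C)C)(C(C)C)C(C)C)c(OC)c4)OC23SC | intermediate (not isolated)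
20 | methyl (2R,3S)-2-[3,5-dimethoxy-4-(triisopropylsilyloxy)phenyl]-7-methoxy-7a-(methylsulfanyl)-3-[(triisopropylsilyloxy)methyl]-2,3,3a,7a-tetrahydro-1-benzofuran-5-carboxylate (C3a and C7a not defined) | COC(=O)C1=CC2[C@@H](CO[Si](C(C)C)(C(C)C)C(C)C)[C@H](c3cc(OC)c(O[Si](C(C)C)(C(C)C)C(C)C)c(OC)c3)OC2(SC)C(OC)=C1 | intermediate (not isolated)
21 | methyl (2R,3S)-2-[3,5-dimethoxy-4-(triisopropylsilyloxy)phenyl]-7-methoxy-3-[(triisopropylsilyloxy)methyl]-2,3-dihydro-1-benzofuran-5-carboxylate | COc1cc([C@@H]2Oc3c(OC)cc(C(=O)OC)cc3[C@H]2CO[Si](C(C)C)(C(C)C)C(C)C)cc(OC)c1O[Si](C(C)C)(C(C)C)C(C)C | intermediate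
22 | {(2R,3S)-2-[3,5-dimethoxy-4-(triisopropylsilyloxy)phenyl]-7-methoxy-3-[(triisopropylsilyloxy)methyl]-2,3-dihydro-1-benzofuran-5-yl}methanol | COc1cc([C@@H]2Oc3c(OC)cc(CO)cc3[C@H]2CO[Si](C(C)C)(C(C)C)C(C)C)cc(OC)c1O[Si](C(C)C)(C(C)C)C(C)C | intermediate
23 | methyl (triphenylphosphoranylidene)acetate | COC(=O)C=P(c1ccccc1)(c1ccccc1)c1ccccc1 | starting material
24 | (2R,3S)-2-[3,5-dimethoxy-4-(triisopropylsilyloxy)phenyl]-7-methoxy-3-[(triisopropylsilyloxy)methyl]-2,3-dihydro-1-benzofuran-5-carbaldehyde | COc1cc([C@@H]2Oc3c(OC)cc(C=O)cc3[C@H]2CO[Si](C(C)C)(C(C)C)C(C)C)cc(OC)c1O[Si](C(C)C)(C(C)C)C(C)C | intermediate (not isolated)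
25 | methyl (2E)-3-{(2R,3S)-2-[3,5-dimethoxy-4-(triisopropylsilyloxy)phenyl]-7-methoxy-3-[(triisopropylsilyloxy)methyl]-2,3-dihydro-1-benzofuran-5-yl}prop-2-enoate | COc1cc([C@@H]2Oc3c(OC)cc(/C=C/C(=O)OC)cc3[C@H]2CO[Si](C(C)C)(C(C)C)C(C)C)cc(OC)c1O[Si](C(C)C)(C(C)C)C(C)C | intermediate
26 | (2E)-3-{(2R,3S)-2-[3,5-dimethoxy-4-(triisopropylsilyloxy)phenyl]-7-methoxy-3-[(triisopropylsilyloxy)methyl]-2,3-dihydro-1-benzofuran-5-yl}prop-2-en-1-ol | COc1cc([C@@H]2Oc3c(OC)cc(/C=C/CO)cc3[C@H]2CO[Si](C(C)C)(C(C)C)C(C)C)cc(OC)c1O[Si](C(C)C)(C(C)C)C(C)C | intermediate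
27 | 4-[(2R,3S)-3-(hydroxymethyl)-5-[(1E)-3-hydroxyprop-1-en-1-yl]-7-methoxy-2,3-dihydro-1-benzofuran-2-yl]-2,6-dimethoxyphenol | COc1cc([C@@H]2Oc3c(OC)cc(/C=C/CO)cc3[C@H]2CO)cc(OC)c1O | target

## Step count and least certain steps

Total: 16 steps. Longest linear sequence: 12 steps (steps 1, 3–8 and 12–16, from 1 to 27; the branch from 3 through step 2 is equally long). The pyrone branch (steps 9–11) is three steps.

**Step 12 (key step).**
- What may go wrong: the cycloaddition may be outrun by hydrolysis or oligomerisation of the acid-labile acetal, because the second bond joins two fully substituted carbons and the 3-methoxy group raises the LUMO of the diene. A second failure mode is aromatisation with loss of the ring oxygen and retention of sulfur.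
- Fallback, from 12 and 15 back to 21: the more electron-poor bromopyrone 15 is used as the diene under the same conditions and should give the 7-bromo ester F1. This ordinary aryl bromide is borylated (B2pin2, PdCl2(dppf), KOAc, dioxane, 80 °C) to the 7-pinacolboronate ester F2, oxidised (H2O2, pH 7 buffer) to the 7-hydroxy ester F3, and methylated (MeI, K2CO3, acetone) to 21.

**Step 10.**
- What may go wrong: opening of the pyrone ring by the nucleophilic oxidant (conjugate addition at C6), or protodeboronation of the α-boryl lactone during the aqueous oxidation.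
- Fallback, from 16 back to 18: 16 is isolated by filtration and the C3–OMe bond is formed directly by copper-mediated oxidative coupling with methanol (Cu(OAc)2 cat., MeOH, Et3N, 4 Å sieves, O2, 25 °C; Chan–Lam etherification). This skips 17 and makes no compound outside the list (F0). If the borylation itself fails, the bromine is carried through the cycloaddition as in the fallback for step 12.

**Step 7.**
- What may go wrong: ionisation of the benzylic C–O bond at 100 °C under the weakly Lewis-acidic thionation conditions, leading to thiono-to-thiolo rearrangement or epimerisation at the aryl-bearing carbon.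
- Fallback, from 10 back to 12 without any C=S compound (it also bypasses step 8): iBu2AlH at −78 °C gives the lactol F4. PhSO2H with CaCl2 in CH2Cl2 gives the anomeric phenyl sulfone F5. LiN(iPr)2 and then MeSSMe give the α-(methylsulfanyl) sulfone F6, which is not isolated; on warming with iPr2NEt it loses benzenesulfinate and H-4 to give 12 (Ley-type sulfone chemistry).

**Step 3.**
- What may go wrong: slow or incomplete lactonisation of 6, and retro-aldol cleavage or epimerisation next to the imide if the ring closure is forced.
- Fallback, from 6 back to 8: 6 is isolated after the oxidative work-up and treated with LiOH/H2O2 (0 to 25 °C), which hydrolyses both the imide and the methyl ester to the hydroxy diacid F7. Acidification closes the only possible five-membered lactone and gives 8, bypassing 7.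

**Step 16.**
- What may go wrong: phenoxide-driven opening of the O1–C2 bond, or incomplete cleavage of the hindered primary silyl ether on a polar triol that is hard to free from ammonium salts.
- Fallback, from 25 back to 27: both silyl groups are removed at the enoate stage with HF·pyridine in THF/pyridine to give the deprotected enoate F8, and excess iBu2AlH (CH2Cl2, −78 °C) reduces F8 to 27.

## Further compounds

F1 | step 12 | methyl (2R,3S)-7-bromo-2-[3,5-dimethoxy-4-(triisopropylsilyloxy)phenyl]-3-[(triisopropylsilyloxy)methyl]-2,3-dihydro-1-benzofuran-5-carboxylate | COc1cc([C@@H]2Oc3c(Br)cc(C(=O)OC)cc3[C@H]2CO[Si](C(C)C)(C(C)C)C(C)C)cc(OC)c1O[Si](C(C)C)(C(C)C)C(C)C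
F2 | step 12 | methyl (2R,3S)-2-[3,5-dimethoxy-4-(triisopropylsilyloxy)phenyl]-7-(4,4,5,5-tetramethyl-1,3,2-dioxaborolan-2-yl)-3-[(triisopropylsilyloxy)methyl]-2,3-dihydro-1-benzofuran-5-carboxylate | COc1cc([C@@H]2Oc3c(B4OC(C)(C)C(C)(C)O4)cc(C(=O)OC)cc3[C@H]2CO[Si](C(C)C)(C(C)C)C(C)C)cc(OC)c1O[Si](C(C)C)(C(C)C)C(C)C
F3 | step 12 | methyl (2R,3S)-2-[3,5-dimethoxy-4-(triisopropylsilyloxy)phenyl]-7-hydroxy-3-[(triisopropylsilyloxy)methyl]-2,3-dihydro-1-benzofuran-5-carboxylate | COc1cc([C@@H]2Oc3c(O)cc(C(=O)OC)cc3[C@H]2CO[Si](C(C)C)(C(C)C)C(C)C)cc(OC)c1O[Si](C(C)C)(C(C)C)C(C)C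
F0 | step 10 | none | none
F4 | step 7 | (4S,5R)-5-[3,5-dimethoxy-4-(triisopropylsilyloxy)phenyl]-4-[(triisopropylsilyloxy)methyl]oxolan-2-ol (anomeric mixture) | OC1C[C@@H](CO[Si](C(C)C)(C(C)C)C(C)C)[C@H](c2cc(OC)c(O[Si](C(C)C)(C(C)C)C(C)C)c(OC)c2)O1
F5 | step 7 | (2R,3S)-2-[3,5-dimethoxy-4-(triisopropylsilyloxy)phenyl]-5-(phenylsulfonyl)-3-[(triisopropylsilyloxy)methyl]oxolane (anomeric mixture) | O=S(=O)(c1ccccc1)C1C[C@@H](CO[Si](C(C)C)(C(C)C)C(C)C)[C@H](c2cc(OC)c(O[Si](C(C)C)(C(C)C)C(C)C)c(OC)c2)O1
F6 | step 7 | (2R,3S)-2-[3,5-dimethoxy-4-(triisopropylsilyloxy)phenyl]-5-(methylsulfanyl)-5-(phenylsulfonyl)-3-[(triisopropylsilyloxy)methyl]oxolane | CSC1(S(=O)(=O)c2ccccc2)C[C@@H](CO[Si](C(C)C)(C(C)C)C(C)C)[C@H](c2cc(OC)c(O[Si](C(C)C)(C(C)C)C(C)C)c(OC)c2)O1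
F7 | step 3 | (2R)-2-{(R)-[3,5-dimethoxy-4-(triisopropylsilyloxy)phenyl](hydroxy)methyl}butanedioic acid | OC(=O)C[C@@H](C(=O)O)[C@@H](O)c1cc(OC)c(O[Si](C(C)C)(C(C)C)C(C)C)c(OC)c1
F8 | step 16 | methyl (2E)-3-[(2R,3S)-2-(4-hydroxy-3,5-dimethoxyphenyl)-3-(hydroxymethyl)-7-methoxy-2,3-dihydro-1-benzofuran-5-yl]prop-2-enoate | COc1cc([C@@H]2Oc3c(OC)cc(/C=C/C(=O)OC)cc3[C@H]2CO)cc(OC)c1O
A1 | alternative 1 | methyl (2E)-3-{4-acetoxy-3-[(E)-2-(4-benzyloxy-3,5-dimethoxyphenyl)ethenyl]-5-methoxyphenyl}prop-2-enoate | COC(=O)/C=C/c1cc(OC)c(OC(C)=O)c(/C=C/c2cc(OC)c(OCc3ccccc3)c(OC)c2)c1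
A2 | alternative 1 | methyl (2E)-3-{4-acetoxy-3-[(4S,5S)-4-(4-benzyloxy-3,5-dimethoxyphenyl)-1,3-dioxan-5-yl]-5-methoxyphenyl}prop-2-enoate | COc1cc([C@H]2OCOC[C@@H]2c3cc(/C=C/C(=O)OC)cc(OC)c3OC(C)=O)cc(OC)c1OCc1ccccc1
A3 | alternative 2 | (2S)-2-(5-bromo-2-hydroxy-3-methoxyphenyl)-3-(4-hydroxy-3,5-dimethoxyphenyl)propan-1-ol | COc1cc(C[C@H](CO)c2cc(Br)cc(OC)c2O)cc(OC)c1O
A4 | alternative 2 | [(2R,3S)-5-bromo-2-(4-hydroxy-3,5-dimethoxyphenyl)-7-methoxy-2,3-dihydro-1-benzofuran-3-yl]methanol | COc1cc([C@@H]2Oc3c(OC)cc(Br)cc3[C@H]2CO)cc(OC)c1O
A5 | alternative 3 | 5-chloro-7-methoxy-1-benzofuran | COc1cc(Cl)cc2ccoc12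
A6 | alternative 3 | 4-iodo-2,6-dimethoxyphenyl 2,2-dimethylpropanoate | COc1cc(I)cc(OC)c1OC(=O)C(C)(C)C
A7 | alternative 3 | methyl (2R,3S)-5-chloro-2-[3,5-dimethoxy-4-(2,2-dimethylpropanoyloxy)phenyl]-7-methoxy-2,3-dihydro-1-benzofuran-3-carboxylate (cis) | COc1cc([C@@H]2Oc3c(OC)cc(Cl)cc3[C@@H]2C(=O)OC)cc(OC)c1OC(=O)C(C)(C)C
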